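**Retrosynthetic overview**
1. 31 ⇒ C9‑vinyl diester 29 + 4‑bromofuran‑2(5H)‑one 30 (Mizoroki–Heck, last step); the C6/C7/C8 oxygens come from C6‑enone 23 by reactions that touch only carbonyl‑activated positions, so C3=C4 and the vinyl group survive.
2. 23 ⇒ C8‑enone 21 (MeLi, oxidative 1,3‑transposition) ⇒ vinyl ketone 19 ⇒ bicyclic enone 16, by a Birch‑type reductive aldol that sets H10 (trans fusion) and the quaternary C9.
3. 16 ⇒ monocyclic enone 8 by the key [3+3] annulation: an allyl ylide joins C1 to C10 (conjugate addition) and C3 to C4 (Wittig) in one operation, building ring A with its C3=C4 bond; the extra C1=C2 bond is then hydrogenated and C9=C10 restored.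
4. Enabling feature: ring A (C1, C2, C3, C4, C5, C10) is a cyclohexene whose C1–C3 carry only hydrogen, whose C3=C4 bond bears the C18 methyl and ends at the quaternary C5, and whose C10 is β to the oxygenated C8 of ring B. C10–C5–C4 is therefore an enone β‑carbon/methyl ketone pair that a three‑carbon allyl bis‑nucleophile can bridge.
5. Ring order: ring B first (catalytic asymmetric Diels–Alder sets C5, the only stereocentre carried through the key step), then ring A (step 6); the preformed butenolide ring is attached last.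

Key step: step 6

Remark: bicyclic compounds are named with clerodane locants (ring A = C1, C2, C3, C4, C5, C10; ring B = C5 to C10; methyls C17 on C8, C18 on C4, C19 on C5, C20 on C9; C11–C16 = side chain), α being the face of the C5 methyl and β the opposite face; the TADDOL antipode in step 1 is assumed to be the one that gives (1R,2S)‑3, its mirror image being equally available.

**Step 1**
Reactants: 1 (E)‑3‑(tert‑butyldimethylsilyloxy)‑N,N‑dimethylbuta‑1,3‑dien‑1‑amine; 2 methacrolein
Product: 3 (1R,2S)‑4‑(tert‑butyldimethylsilyloxy)‑2‑(dimethylamino)‑1‑methylcyclohex‑3‑ene‑1‑carbaldehyde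
Conditions: 1‑naphthyl‑TADDOL (20 mol%), toluene, −80 °C
Reagents that add atoms: none
Why: Hydrogen‑bond‑catalysed Diels–Alder reaction of a 1‑amino‑3‑siloxy diene with an α‑substituted acrolein, in which the amino terminus bonds to the α‑carbon through an endo transition state and the chiral diol shields one face of the bound aldehyde, so the quaternary carbon (future C5) should form as R and the amino carbon as S.

**Step 2**
Reactants: 3 Diels–Alder adduct
Product: 5 (4R)‑4‑(1‑hydroxyethyl)‑4‑methylcyclohex‑2‑en‑1‑one (carbinol epimers), via bromomagnesium alkoxide 4 (not isolated)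
Conditions: MeMgBr, THF, −78 °C; then 1 M HCl, THF, 0 °C → rt
Reagents that add atoms: methylmagnesium bromide, C[Mg]Br
Why: Grignard 1,2‑addition to the aldehyde (carbinol configuration irrelevant), then acid hydrolysis of the silyl enol ether and β‑elimination of dimethylamine should unmask the enone without touching the quaternary centre.

**Step 3**
Reactants: 5 hydroxyethyl enone
Product: 6 (4R)‑4‑acetyl‑4‑methylcyclohex‑2‑en‑1‑one
Conditions: DMP (1,1,1‑triacetoxy‑1,1‑dihydro‑1,2‑benziodoxol‑3(1H)‑one), CH2Cl2, rt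
Reagents that add atoms: none
Why: Periodinane oxidation of the secondary alcohol to the methyl ketone under neutral conditions that leave the enone and the stereocentre alone.

**Step 4**
Reactants: 6 acetyl enone
Product: 7 (4R)‑4‑acetyl‑2‑iodo‑4‑methylcyclohex‑2‑en‑1‑one
Conditions: I2, pyridine/CH2Cl2 (1:1), 0 °C → rt
Reagents that add atoms: iodine, II
Why: α‑Iodination of the enone by the pyridine addition/iodination/elimination sequence, a reaction type established for 4,4‑disubstituted cyclohexenones and not expected to enolise the acetyl group.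

**Step 5**
Reactants: 7 iodo enone
Product: 8 (4R)‑4‑acetyl‑2,4‑dimethylcyclohex‑2‑en‑1‑one
Conditions: Me4Sn, PdCl2(PhCN)2 (5 mol%), AsPh3, CuI, NMP, 80 °C
Reagents that add atoms: tetramethylstannane, C[Sn](C)(C)C
Why: Stille cross‑coupling of the α‑iodoenone installs the future C20 methyl without involving any stereocentre.

**Step 6**
Reactants: 8 (4R)‑4‑acetyl‑2,4‑dimethylcyclohex‑2‑en‑1‑one; 9 allyltriphenylphosphonium bromide
Product: 13 4,5α,9‑trimethyl‑Δ1,3‑hexalin‑8‑one (C9/C10 epimers), via allylidenetriphenylphosphorane 10 (not isolated), via vinylphosphonium enolate 11 (not isolated), via allylic ylide 12 (not isolated)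
Conditions: n‑BuLi, THF, 0 °C (9 → 10); then 8, −78 °C → rt → 60 °C
Reagents that add atoms: none
Why: Proposed new method: the semi‑stabilised ylide 10 should add through its γ‑carbon to C10 of the enone (conjugate addition) to give 11, a proton shift from C1 to the enolate gives the allylic ylide 12, and its phosphorus‑bearing C3 then olefinates the C4 acetyl carbonyl intramolecularly (Wittig) with loss of Ph3PO, leaving ring A as a cyclohexa‑1,3‑diene; the closest known reaction type is the Michael/Wittig cyclohexadiene annulation of allylidenetriphenylphosphorane with α,β‑unsaturated ketones, where the enone's own carbonyl is olefinated, whereas here it is a separate methyl ketone held 1,3 to the acceptor carbon. Ring A closes in the Wittig event, a 6‑exo‑trig attack of C3 on the exocyclic C4=O across the C10–C5–C4 unit. New stereocentres form at C10 (face of ylide attack) and C9 (ketonisation) without reliable control, which is accepted by design because both are erased in step 8 and re‑set in step 9, while the quaternary C5 cannot epimerise. The step needs γ‑conjugate addition to win over direct Wittig reaction at either carbonyl, which the substrate favours because the ring carbonyl is conjugated and α‑methylated, the acetyl group is neopentylic and the γ‑carbon of 10 is an unhindered CH2. After conjugate addition only the acetyl group can close a ring, since olefination of the ring carbonyl would give an anti‑Bredt bridgehead alkene. The cisoid C1=C2 geometry needed for closure should be reached through the delocalised ylide, as in the known annulation.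

**Step 7**
Reactants: 13 ring‑A diene ketone
Product: 14 4,5α,9‑trimethyl‑Δ3‑octalin‑8‑one (C9/C10 epimers)
Conditions: H2 (1 atm), RhCl(PPh3)3 (5 mol%), benzene, rt
Reagents that add atoms: none
Why: Homogeneous hydrogenation with this sterically selective catalyst should reduce the cis‑disubstituted C1=C2 bond by 1,2‑addition and leave the trisubstituted C3=C4 bond next to the quaternary C5 and the ketone untouched.

**Step 8**
Reactants: 14 octalinone
Product: 16 4,5α,9‑trimethyl‑Δ3,9(10)‑hexalin‑8‑one, via silyl enol ether 15 (not isolated)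
Conditions: Me3SiCl, NaI, Et3N, MeCN, rt; then Pd(OAc)2 (10 mol%), O2 (1 atm), DMSO, rt
Reagents that add atoms: none
Why: Equilibrating silylation should favour the more substituted C8=C9 silyl enol ether, and Saegusa–Ito oxidation (syn β‑hydride elimination of H10 from the divalent palladium enolate) then gives the tetrasubstituted enone, erasing the uncontrolled C9 and C10 centres so that both ring‑fusion isomers converge.

**Step 9**
Reactants: 16 bicyclic enone
Product: 18 9β‑(1‑hydroxyethyl)‑4,5α,9α‑trimethyl‑10βH‑Δ3‑octalin‑8‑one (carbinol epimers), via lithium enolate 17 (not isolated)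
Conditions: Li, NH3(l)/THF, t‑BuOH (1.0 equiv), −78 °C; isoprene; evaporate NH3; THF, −78 °C, CH3CHO; aq. NH4Cl
Reagents that add atoms: acetaldehyde, CC=O
Why: Birch‑type enone reduction protonates C10 to give the trans‑fused lithium enolate (H10 anti to the axial C5 methyl), and this regiodefined enolate should add to acetaldehyde (aldol) from the β face, anti to the 1,3‑diaxial C5 methyl, fixing C9 with methyl α and the side‑chain carbon β.

**Step 10**
Reactants: 18 aldol
Product: 19 4,5α,9α‑trimethyl‑9β‑vinyl‑10βH‑Δ3‑octalin‑8‑one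
Conditions: methyl N‑(triethylammoniosulfonyl)carbamate, benzene, 50 °C
Reagents that add atoms: none
Why: Syn‑elimination through the sulfamate ester under neutral conditions (no retro‑aldol) can only give the vinyl group, because C9 is quaternary and the carbinol methyl holds the only β‑hydrogens.

**Step 11**
Reactants: 19 vinyl ketone
Product: 21 4,5α,9α‑trimethyl‑9β‑vinyl‑10βH‑Δ3,6‑hexalin‑8‑one, via silyl enol ether 20 (not isolated)
Conditions: LiN(i‑Pr)2, THF, −78 °C; Me3SiCl; then Pd(OAc)2 (10 mol%), O2 (1 atm), DMSO, rt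
Reagents that add atoms: none
Why: Deprotonation is only possible at C7 (C9 is quaternary), and Saegusa–Ito oxidation of the silyl enol ether introduces the C6=C7 bond without changing any stereocentre.

**Step 12**
Reactants: 21 C8‑enone
Product: 22 4,5α,8,9α‑tetramethyl‑9β‑vinyl‑10βH‑Δ3,6‑hexalin‑8‑ol (C8 epimers)
Conditions: MeLi, Et2O/THF, −78 °C; aq. NH4Cl at −78 °C
Reagents that add atoms: methyllithium, [Li]C
Why: 1,2‑Addition of MeLi to a non‑enolisable enone brings in C17, the C8 configuration being irrelevant because C8 becomes sp2 in step 13, and the cold quench avoids an anionic oxy‑Cope of the 3‑oxido‑1,5‑diene.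

**Step 13**
Reactants: 22 tertiary allylic alcohol
Product: 23 4,5α,8,9α‑tetramethyl‑9β‑vinyl‑10βH‑Δ3,7‑hexalin‑6‑one
Conditions: pyridinium chlorochromate [C5H5NH][CrO3Cl], 4 Å MS, CH2Cl2, rt
Reagents that add atoms: pyridinium chlorochromate, [O-][Cr](=O)(=O)Cl.c1cc[nH+]cc1
Why: Babler–Dauben oxidative transposition, in which the chromate ester shifts [3,3] to C6 and is oxidised, moves the oxygen function from C8 to C6 and places the C7=C8 bond with its methyl group.

**Step 14**
Reactants: 23 C6‑enone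
Product: 24 7β,8β‑epoxy‑4,5α,8α,9α‑tetramethyl‑9β‑vinyl‑10βH‑Δ3‑octalin‑6‑one
Conditions: 30% H2O2, NaOH, MeOH, 0 °C → rt
Reagents that add atoms: hydrogen peroxide, OO
Why: Weitz–Scheffer nucleophilic epoxidation acts only on the enone double bond (C3=C4 and the vinyl group are inert to hydroperoxide anion), and axial attack on C8 from the β face, anti to the axial C9 methyl, should place the C8 oxygen β.

**Step 15**
Reactants: 24 epoxy ketone
Product: 25 8β‑hydroxy‑4,5α,8α,9α‑tetramethyl‑9β‑vinyl‑10βH‑Δ3‑octalin‑6‑one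
Conditions: SmI2, THF/MeOH, −90 °C
Reagents that add atoms: none
Why: Single‑electron reduction of the α,β‑epoxy ketone cleaves only the C7–O bond next to the ketyl, giving the β‑hydroxy ketone with the C8 configuration retained (OH β, methyl α).

**Step 16**
Reactants: 25 β‑hydroxy ketone
Product: 26 7β,8β‑dihydroxy‑4,5α,8α,9α‑tetramethyl‑9β‑vinyl‑10βH‑Δ3‑octalin‑6‑one
Conditions: LiN(i‑Pr)2 (3 equiv), THF, −78 °C; trans‑2‑(phenylsulfonyl)‑3‑phenyloxaziridine; AcOH at −78 °C
Reagents that add atoms: trans‑2‑(phenylsulfonyl)‑3‑phenyloxaziridine, O=S(=O)(c1ccccc1)N1OC1c1ccccc1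
Why: Enolate hydroxylation with an N‑sulfonyloxaziridine, in which the alkoxide–enolate dianion can only form towards C7 and the oxidant should approach from the β face because the α face is blocked by the two 1,3‑diaxial methyls on C5 and C9, giving the equatorial 7β‑OH.

**Step 17**
Reactants: 26 diol ketone
Product: 27 8β‑hydroxy‑7β‑(isobutyryloxy)‑4,5α,8α,9α‑tetramethyl‑9β‑vinyl‑10βH‑Δ3‑octalin‑6‑one
Conditions: (i‑PrCO)2O, Et3N, DMAP (cat.), CH2Cl2, 0 °C → rt
Reagents that add atoms: isobutyric anhydride, CC(C)C(=O)OC(=O)C(C)C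
Why: DMAP‑catalysed acylation should take only the secondary C7 hydroxyl, the tertiary C8 hydroxyl next to the quaternary C9 being inert under these conditions.

**Step 18**
Reactants: 27 keto isobutyrate
Product: 28 7β‑(isobutyryloxy)‑4,5α,8α,9α‑tetramethyl‑9β‑vinyl‑10βH‑Δ3‑octalin‑6α,8β‑diol
Conditions: Me4NBH(OAc)3, MeCN/AcOH, −20 °C
Reagents that add atoms: none
Why: Hydroxyl‑directed triacetoxyborohydride reduction, in which the axial 8β‑OH binds boron and delivers hydride to the β face of the C6 ketone (1,3‑anti outcome), should give the equatorial 6α‑OH while the mildly acidic medium prevents acyl migration.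

**Step 19**
Reactants: 28 diol isobutyrate
Product: 29 6α‑acetoxy‑8β‑hydroxy‑7β‑(isobutyryloxy)‑4,5α,8α,9α‑tetramethyl‑9β‑vinyl‑10βH‑Δ3‑octalin
Conditions: Ac2O, pyridine, DMAP (cat.), CH2Cl2, rt
Reagents that add atoms: acetic anhydride, CC(=O)OC(C)=O
Why: DMAP‑catalysed acetylation of the only remaining secondary hydroxyl, the hindered tertiary C8 hydroxyl staying free.

**Step 20**
Reactants: 29 vinyl diester; 30 4‑bromofuran‑2(5H)‑one
Product: 31 CNP0207114.1
Conditions: Pd(OAc)2 (10 mol%), P(o‑tol)3, NaOAc, n‑Bu4NCl, DMF, 80 °C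
Reagents that add atoms: none
Why: Mizoroki–Heck reaction, in which oxidative addition of the β‑bromobutenolide, insertion of the terminal vinyl group with palladium on C11 and syn β‑hydride elimination should give the E‑C11=C12 bond, double‑bond migration being impossible because C9 is quaternary.

**Compound list**
1 | (E)‑3‑(tert‑butyldimethylsilyloxy)‑N,N‑dimethylbuta‑1,3‑dien‑1‑amine | CN(C)/C=C/C(=C)O[Si](C)(C)C(C)(C)C | starting material
2 | methacrolein (2‑methylprop‑2‑enal) | CC(=C)C=O | starting material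
3 | (1R,2S)‑4‑(tert‑butyldimethylsilyloxy)‑2‑(dimethylamino)‑1‑methylcyclohex‑3‑ene‑1‑carbaldehyde (amino cis to CHO) | O=C[C@@]1(C)[C@@H](N(C)C)C=C(O[Si](C)(C)C(C)(C)C)CC1 | intermediate
4 | bromomagnesium alkoxide of the methyl carbinol from 3 (not isolated) | CC(O[Mg]Br)[C@@]1(C)[C@@H](N(C)C)C=C(O[Si](C)(C)C(C)(C)C)CC1 | intermediate
5 | (4R)‑4‑(1‑hydroxyethyl)‑4‑methylcyclohex‑2‑en‑1‑one (carbinol epimers) | CC(O)[C@@]1(C)C=CC(=O)CC1 | intermediate
6 | (4R)‑4‑acetyl‑4‑methylcyclohex‑2‑en‑1‑one | CC(=O)[C@@]1(C)C=CC(=O)CC1 | intermediate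
7 | (4R)‑4‑acetyl‑2‑iodo‑4‑methylcyclohex‑2‑en‑1‑one | CC(=O)[C@@]1(C)C=C(I)C(=O)CC1 | intermediate
8 | (4R)‑4‑acetyl‑2,4‑dimethylcyclohex‑2‑en‑1‑one | CC(=O)[C@@]1(C)C=C(C)C(=O)CC1 | intermediate
9 | allyltriphenylphosphonium bromide | C=CC[P+](c1ccccc1)(c1ccccc1)c1ccccc1.[Br-] | starting material
10 | allylidenetriphenylphosphorane (not isolated) | C=CC=P(c1ccccc1)(c1ccccc1)c1ccccc1 | intermediate
11 | vinylphosphonium enolate from γ‑conjugate addition of 10 to 8 (zwitterion, C10 epimers, not isolated) | CC(=O)[C@@]1(C)C(C/C=C/[P+](c2ccccc2)(c2ccccc2)c2ccccc2)C(C)=C([O-])CC1 | intermediate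
12 | allylic ylide after the C1‑to‑O proton shift (C9/C10 epimers, not isolated) | CC(=O)[C@@]1(C)C(C=CC=P(c2ccccc2)(c2ccccc2)c2ccccc2)C(C)C(=O)CC1 | intermediate
13 | 4,5α,9‑trimethyl‑Δ1,3‑hexalin‑8‑one = (4aR)‑1,4a,5‑trimethyl‑3,4,4a,8a‑tetrahydronaphthalen‑2(1H)‑one (C9/C10 epimers) | C1CC(=O)C(C)C2C=CC=C(C)[C@]12C | intermediate
14 | 4,5α,9‑trimethyl‑Δ3‑octalin‑8‑one = (4aR)‑1,4a,5‑trimethyl‑3,4,4a,7,8,8a‑hexahydronaphthalen‑2(1H)‑one (C9/C10 epimers) | C1CC(=O)C(C)C2CCC=C(C)[C@]12C | intermediate
15 | 8‑(trimethylsilyloxy)‑4,5α,9‑trimethyl‑Δ3,8‑hexalin (C10 epimers, not isolated) | C1CC(O[Si](C)(C)C)=C(C)C2CCC=C(C)[C@]12C | intermediate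
16 | 4,5α,9‑trimethyl‑Δ3,9(10)‑hexalin‑8‑one = (4aS)‑1,4a,5‑trimethyl‑4,4a,7,8‑tetrahydronaphthalen‑2(3H)‑one | C1CC(=O)C(C)=C2CCC=C(C)[C@]12C | intermediate
17 | lithium 4,5α,9‑trimethyl‑10βH‑Δ3,8‑hexalin‑8‑olate (trans‑fused, not isolated) | C1CC([O-])=C(C)[C@H]2CCC=C(C)[C@]12C.[Li+] | intermediate
18 | 9β‑(1‑hydroxyethyl)‑4,5α,9α‑trimethyl‑10βH‑Δ3‑octalin‑8‑one (trans‑fused, carbinol epimers) | C1CC(=O)[C@](C)(C(C)O)[C@H]2CCC=C(C)[C@]12C | intermediate
19 | 4,5α,9α‑trimethyl‑9β‑vinyl‑10βH‑Δ3‑octalin‑8‑one | C1CC(=O)[C@](C)(C=C)[C@H]2CCC=C(C)[C@]12C | intermediate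
20 | 8‑(trimethylsilyloxy)‑4,5α,9α‑trimethyl‑9β‑vinyl‑10βH‑Δ3,7‑hexalin (not isolated) | C1C=C(O[Si](C)(C)C)[C@](C)(C=C)[C@H]2CCC=C(C)[C@]12C | intermediate
21 | 4,5α,9α‑trimethyl‑9β‑vinyl‑10βH‑Δ3,6‑hexalin‑8‑one | C1=CC(=O)[C@](C)(C=C)[C@H]2CCC=C(C)[C@]12C | intermediate
22 | 4,5α,8,9α‑tetramethyl‑9β‑vinyl‑10βH‑Δ3,6‑hexalin‑8‑ol (C8 epimers) | C1=CC(C)(O)[C@](C)(C=C)[C@H]2CCC=C(C)[C@]12C | intermediate
23 | 4,5α,8,9α‑tetramethyl‑9β‑vinyl‑10βH‑Δ3,7‑hexalin‑6‑one | O=C1C=C(C)[C@](C)(C=C)[C@H]2CCC=C(C)[C@]12C | intermediate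
24 | 7β,8β‑epoxy‑4,5α,8α,9α‑tetramethyl‑9β‑vinyl‑10βH‑Δ3‑octalin‑6‑one | O=C1[C@@H]3O[C@]3(C)[C@](C)(C=C)[C@H]2CCC=C(C)[C@]12C | intermediate
25 | 8β‑hydroxy‑4,5α,8α,9α‑tetramethyl‑9β‑vinyl‑10βH‑Δ3‑octalin‑6‑one | O=C1C[C@](C)(O)[C@](C)(C=C)[C@H]2CCC=C(C)[C@]12C | intermediate
26 | 7β,8β‑dihydroxy‑4,5α,8α,9α‑tetramethyl‑9β‑vinyl‑10βH‑Δ3‑octalin‑6‑one | O=C1[C@H](O)[C@](C)(O)[C@](C)(C=C)[C@H]2CCC=C(C)[C@]12C | intermediate
27 | 8β‑hydroxy‑7β‑(isobutyryloxy)‑4,5α,8α,9α‑tetramethyl‑9β‑vinyl‑10βH‑Δ3‑octalin‑6‑one | O=C1[C@H](OC(=O)C(C)C)[C@](C)(O)[C@](C)(C=C)[C@H]2CCC=C(C)[C@]12C | intermediate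
28 | 7β‑(isobutyryloxy)‑4,5α,8α,9α‑tetramethyl‑9β‑vinyl‑10βH‑Δ3‑octalin‑6α,8β‑diol | O[C@H]1[C@H](OC(=O)C(C)C)[C@](C)(O)[C@](C)(C=C)[C@H]2CCC=C(C)[C@]12C | intermediate
29 | 6α‑acetoxy‑8β‑hydroxy‑7β‑(isobutyryloxy)‑4,5α,8α,9α‑tetramethyl‑9β‑vinyl‑10βH‑Δ3‑octalin | CC(=O)O[C@H]1[C@H](OC(=O)C(C)C)[C@](C)(O)[C@](C)(C=C)[C@H]2CCC=C(C)[C@]12C | intermediate
30 | 4‑bromofuran‑2(5H)‑one | O=C1OCC(Br)=C1 | starting material
31 | CNP0207114.1, (5R,6R,7S,8R,9R,10S)‑6‑acetoxy‑8‑hydroxy‑7‑(isobutyryloxy)cleroda‑3,11E,13‑trien‑15,16‑olide | CC(=O)O[C@H]1[C@H](OC(=O)C(C)C)[C@](C)(O)[C@](C)(/C=C/C2=CC(=O)OC2)[C@H]2CCC=C(C)[C@]12C | target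

**Step count and risks**
Total: 20 steps. Longest linear sequence: 20 steps (1 and 2 to 31); 9 and 30 are commercial and enter directly.

Step 6 (proposed new method). What may go wrong: direct Wittig olefination of the ring carbonyl or the acetyl group by the α‑carbon of the ylide instead of γ‑conjugate addition, or a conjugate adduct that does not undergo the proton shift and ring closure. The fallback uses known reactions, sets out from 8 and rejoins the route at 15. Copper‑catalysed conjugate addition of but‑3‑enylmagnesium bromide to 8 (CuBr·SMe2, Me3SiCl, THF, −78 °C) should give the 10‑(but‑3‑enyl) silyl enol ether F1, in which the ring carbonyl is masked regiospecifically. Wittig methylenation of the free acetyl group (Ph3P=CH2, THF, reflux) should give the isopropenyl diene F2. Ring‑closing metathesis (second‑generation Grubbs catalyst, CH2Cl2, 40 °C) then closes C3=C4 and delivers 15, which is oxidised as in the second stage of step 8.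

Step 8. What may go wrong: loss of regiocontrol in the equilibrating silylation (enol ether on the C7 side), or β‑hydride elimination into the C20 methyl giving an exocyclic methylene ketone. The fallback sets out from 14 and rejoins at 16, and makes the regiochemistry irrelevant. Exhaustive dehydrogenation of 14 with IBX (2‑iodoxybenzoic acid, excess, DMSO, 80 °C) should give the cross‑conjugated dienone 4,5α,9‑trimethyl‑Δ3,6,9(10)‑octalintrien‑8‑one F3. Hydrogenation over RhCl(PPh3)3 then reduces only the disubstituted C6=C7 bond and gives 16.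

Step 20. What may go wrong: slow insertion into the neopentylic vinyl group, so that reduction or homocoupling of the bromobutenolide and base‑induced decomposition of the butenolide take over. The fallback sets out from 29 and ends at 31. Cross‑metathesis of 29 with vinylboronic acid pinacol ester (second‑generation Hoveyda–Grubbs catalyst, CH2Cl2, 40 °C) should give the (E)‑alkenylboronate F4. Suzuki–Miyaura coupling of F4 with 30 (Pd(PPh3)4, K3PO4, THF/H2O, 50 °C) should then give 31 with retention of the E geometry.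

**Further compounds**
F1 | step 6 | (4R)‑4‑acetyl‑3‑(but‑3‑enyl)‑2,4‑dimethyl‑1‑(trimethylsilyloxy)cyclohex‑1‑ene (C3 epimers) | CC(=O)[C@@]1(C)C(CCC=C)C(C)=C(O[Si](C)(C)C)CC1
F2 | step 6 | (4R)‑3‑(but‑3‑enyl)‑4‑isopropenyl‑2,4‑dimethyl‑1‑(trimethylsilyloxy)cyclohex‑1‑ene (C3 epimers) | C=C(C)[C@@]1(C)C(CCC=C)C(C)=C(O[Si](C)(C)C)CC1
F3 | step 8 | 4,5α,9‑trimethyl‑Δ3,6,9(10)‑octalintrien‑8‑one (cross‑conjugated dienone) | C1=CC(=O)C(C)=C2CCC=C(C)[C@]12C
F4 | step 20 | (E)‑2‑(pinacolboryl)vinyl analogue of 29 (Bpin on C12) | CC(=O)O[C@H]1[C@H](OC(=O)C(C)C)[C@](C)(O)[C@](C)(/C=C/B3OC(C)(C)C(C)(C)O3)[C@H]2CCC=C(C)[C@]12C
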